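**Retrosynthetic overview**
- The strategy rests on ring A being a 2-alkylphloroglucinol with three different oxygens: C4a lies between C5–OMe and C8a–O1, and C7–OH is para to C4a. Such a ring has to be built with the oxygens already differentiated.
- Ring C (O1–C2) comes from Mitsunobu closure of a 2-(3-hydroxypropyl)phenol, after O-methylation at C5 and global desilylation.
- Ring A comes from a Danheiser benzannulation of 3-(triisopropylsilyloxy)cyclobutenone with a chiral triisopropylsilyl ynol ether. This forms C4a–C5 and C8–C8a and leaves a free OH at C5 and silyl ethers at C8a and C7.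
- The ynol ether comes from a terminal alkyne (acetylide oxidation, O-silylation), itself from the (R)-β-aryl-γ-butyrolactone (lactol, Ohira–Bestmann). The lactone comes from rhodium-catalysed asymmetric conjugate addition of the chromenylboronic acid to furan-2(5H)-one, which sets C3.
- Ring order: the dimethylpyran ring on ring B first (propargyl Claisen cascade on 4-bromoresorcinol, bromine blocking the other ortho site), then ring A (key step), then ring C.

Key step: step 12

Assumption: the target is the (3R)-isoflavan (CIP order at C3: C2 > C1′ > C4 > H), and the facial sense of the (R)-binap rhodium catalyst on furan-2(5H)-one is taken from that established for cyclic enones; should the lactone prove to be S, the (S)-ligand is used instead.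

**Step 1**
Reactants: 1 bromoresorcinol (4-bromobenzene-1,3-diol)
Product: 2 monosilyl ether 2-bromo-5-(triisopropylsilyloxy)phenol
Conditions: i-Pr3SiCl (1.0 equiv), imidazole, CH2Cl2, 0 °C
Reagents that add atoms: chlorotriisopropylsilane, CC(C)[Si](Cl)(C(C)C)C(C)C
Why: Sterically governed monosilylation of a resorcinol: the hydroxyl para to bromine is unhindered, whereas the one ortho to bromine is shielded and less nucleophilic, so the bulky silyl chloride should react at the remote oxygen and leave the ortho-bromophenol free for the next step.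

**Step 2**
Reactants: 2 monosilyl ether 2-bromo-5-(triisopropylsilyloxy)phenol; 3 propargylic chloride 3-chloro-3-methylbut-1-yne
Product: 4 aryl propargyl ether [4-bromo-3-(2-methylbut-3-yn-2-yloxy)phenoxy]triisopropylsilane
Conditions: 3 (1.5 equiv), CuCl2·2H2O (1 mol%), DBU, MeCN, 0 °C
Reagents that add atoms: none
Why: Copper-catalysed O-propargylation of a phenol with a tertiary propargylic chloride (Godfrey conditions), which proceeds through a copper acetylide-derived electrophile and so overcomes the reluctance of the tertiary chloride and the hindered ortho-bromophenoxide towards direct displacement.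

**Step 3**
Reactants: 4 aryl propargyl ether
Product: 7 bromochromene 8-bromo-2,2-dimethyl-5-(triisopropylsilyloxy)-2H-chromene, via allenylphenol 5 (not isolated), via ortho-quinone methide 6 (not isolated)
Conditions: PhNEt2, 180 °C, argon
Reagents that add atoms: none
Why: Aromatic propargyl Claisen rearrangement cascade ([3,3] shift to the ortho carbon, enolisation to the allenylphenol, 1,5-hydrogen shift to the ortho-quinone methide, oxa-6π-electrocyclisation), in which bromine blocks one ortho position so that only the carbon between the two oxygens can accept the new C–C bond and a single chromene regioisomer should form.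

**Step 4**
Reactants: 7 bromochromene
Product: 10 boronic acid [2,2-dimethyl-5-(triisopropylsilyloxy)-2H-chromen-8-yl]boronic acid, via aryllithium 8 (not isolated), via lithium triisopropoxyborate 9 (not isolated)
Conditions: n-BuLi, THF, −78 °C; B(Oi-Pr)3, −78 °C to rt; aq. NH4Cl
Reagents that add atoms: triisopropyl borate, CC(C)OB(OC(C)C)OC(C)C; water, O
Why: Bromine–lithium exchange followed by trapping with a trialkyl borate and mild hydrolysis, a standard arylboronic acid synthesis; the lithium sits para to the silyloxy group, so no silyl migration to carbon is possible, and the chromene is inert at −78 °C.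

**Step 5**
Reactants: 10 boronic acid; 11 butenolide furan-2(5H)-one
Product: 12 lactone (4R)-4-[2,2-dimethyl-5-(triisopropylsilyloxy)-2H-chromen-8-yl]oxolan-2-one
Conditions: [Rh(OH)(cod)]2 (1.5 mol%), (R)-BINAP (3.3 mol%), 11 (3 equiv), dioxane/H2O 10:1, 40–60 °C
Reagents that add atoms: none
Why: Hayashi–Miyaura rhodium-catalysed asymmetric 1,4-addition: the aryl group is transferred from boron to the hydroxorhodium–binap complex, adds to one enantiotopic face of the butenolide at C4 under control of the chiral diphosphine, and the rhodium enolate is hydrolysed, which sets the future C3 stereocentre as R.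

**Step 6**
Reactants: 12 lactone
Product: 13 lactol (4R)-4-[2,2-dimethyl-5-(triisopropylsilyloxy)-2H-chromen-8-yl]oxolan-2-ol (anomer mixture)
Conditions: i-Bu2AlH (1.1 equiv), CH2Cl2, −78 °C; aq. KNaC4H4O6 work-up
Reagents that add atoms: none
Why: Partial reduction of a γ-lactone with i-Bu2AlH at −78 °C, where the tetrahedral aluminium hemiacetal survives until work-up and gives the lactol; the stereocentre is β to the carbonyl and is not epimerisable.

**Step 7**
Reactants: 13 lactol
Product: 15 alkynol (2R)-2-[2,2-dimethyl-5-(triisopropylsilyloxy)-2H-chromen-8-yl]pent-4-yn-1-ol, via hydroxy aldehyde 14 (not isolated)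
Conditions: dimethyl (1-diazo-2-oxopropyl)phosphonate (1.5 equiv), K2CO3, MeOH, 0 °C to rt
Reagents that add atoms: dimethyl (1-diazo-2-oxopropyl)phosphonate, CC(=O)C(=[N+]=[N-])P(=O)(OC)OC
Why: Ohira–Bestmann (Seyferth–Gilbert) homologation of the hydroxy aldehyde that is in equilibrium with the lactol: Horner–Wadsworth–Emmons-type olefination by the diazomethylphosphonate anion, loss of N2 and a 1,2-hydride shift give the terminal alkyne, with one carbon added and the remote stereocentre untouched.

**Step 8**
Reactants: 15 alkynol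
Product: 16 silyl ether tert-butyl-dimethyl-{[(2R)-2-[2,2-dimethyl-5-(triisopropylsilyloxy)-2H-chromen-8-yl]pent-4-yn-1-yl]oxy}silane
Conditions: t-BuMe2SiCl, imidazole, DMF, rt
Reagents that add atoms: tert-butyl(chloro)dimethylsilane, CC(C)(C)[Si](C)(C)Cl
Why: Standard silylation of a primary alcohol (Corey conditions), which masks the future C2 oxygen against the strongly basic next step.

**Step 9**
Reactants: 16 silyl ether
Product: 19 siloxyalkyne (4R)-5-(tert-butyldimethylsilyloxy)-4-[2,2-dimethyl-5-(triisopropylsilyloxy)-2H-chromen-8-yl]-1-(triisopropylsilyloxy)pent-1-yne, via lithium acetylide 17 (not isolated), via lithium ynolate 18 (not isolated)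
Conditions: LiN(SiMe3)2 (2.2 equiv), THF, −78 °C; t-BuOOH (1.05 equiv, in decane), −78 to 0 °C; i-Pr3SiOTf (1.3 equiv), −78 to 0 °C
Reagents that add atoms: tert-butyl hydroperoxide, CC(C)(C)OO; triisopropylsilyl trifluoromethanesulfonate, CC(C)[Si](OS(=O)(=O)C(F)(F)F)(C(C)C)C(C)C
Why: Julia oxidation of a lithium acetylide with lithium tert-butyl peroxide (oxygen transfer with loss of lithium tert-butoxide) gives the lithium ynolate, which the bulky silyl triflate traps on oxygen to give the triisopropylsilyl ynol ether, a general route to isolable siloxyalkynes.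

**Step 10**
Reactants: 20 ethoxycyclobutenone (3-ethoxycyclobut-2-en-1-one)
Product: 21 dione cyclobutane-1,3-dione (present mainly as 3-hydroxycyclobut-2-en-1-one)
Conditions: 2 M aq. HCl, 0 °C to rt; freeze-dry, use at once
Reagents that add atoms: water, O
Why: Acid hydrolysis of a vinylogous ester (enol ether hydrolysis) to the 1,3-dione, which exists mainly as the enol and is used at once because it is not stable on storage.

**Step 11**
Reactants: 21 dione
Product: 22 silyloxycyclobutenone 3-(triisopropylsilyloxy)cyclobut-2-en-1-one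
Conditions: i-Pr3SiOTf, Et3N, CH2Cl2, −78 to 0 °C
Reagents that add atoms: triisopropylsilyl trifluoromethanesulfonate, CC(C)[Si](OS(=O)(=O)C(F)(F)F)(C(C)C)C(C)C
Why: O-Silylation of a vinylogous acid with a silyl triflate and an amine base; the bulky triisopropylsilyl group gives a vinylogous silyl ester that can be handled briefly under anhydrous conditions.

**Step 12**
Reactants: 19 siloxyalkyne; 22 silyloxycyclobutenone
Product: 27 phenol 2-[(2R)-3-(tert-butyldimethylsilyloxy)-2-[2,2-dimethyl-5-(triisopropylsilyloxy)-2H-chromen-8-yl]propyl]-3,5-bis(triisopropylsilyloxy)phenol, via vinylketene 23 (not isolated), via vinylcyclobutenone 24 (not isolated), via dienylketene 25 (not isolated), via cyclohexadienone 26 (not isolated)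
Conditions: 22 (1.5 equiv, added in portions), toluene (0.3 M), 80 °C then 110 °C, sealed tube, argon
Reagents that add atoms: none
Why: Danheiser benzannulation: thermal 4π-electrocyclic opening of 22 gives the 3-silyloxyvinylketene 23, whose ketene C=C bond undergoes a regioselective [2+2] cycloaddition with the ynol ether (the nucleophilic alkyl-bearing alkyne carbon, future C4a, bonds to the ketene carbonyl carbon, future C5, and the oxygen-bearing alkyne carbon, future C8a, bonds to the ketene α-carbon, future C8) to give vinylcyclobutenone 24. A second 4π-opening gives dienylketene 25, and ring A is then closed by a thermal disrotatory 6π-electrocyclisation that rejoins C5 to C6, followed by tautomerisation of dienone 26 to the phenol. The closest known reaction is the benzannulation of 3-alkylcyclobutenones with triisopropylsilyl ynol ethers to resorcinol monosilyl ethers, and the separate events (opening of 3-alkoxycyclobutenones to alkoxyvinylketenes, ketene–siloxyalkyne [2+2]) are each known, the 3-silyloxy group being carried as a spectator that becomes the C7 oxygen. No stereocentre is formed, and the existing C3 centre is neither enolisable nor conjugated to the reacting π system, so it is not at risk under neutral thermal conditions. The selectivity needed is the regiochemistry of the [2+2] step, which the strong polarisation of the ynol ether secures, together with chemoselectivity for the alkyne over the chromene alkene, which follows from the far higher nucleophilicity of the ynol ether towards ketenes. The outcome is a ring A whose three oxygens are already differentiated: free OH at C5, silyl ether at C8a from the alkyne, silyl ether at C7 from the cyclobutenone.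

**Step 13**
Reactants: 27 phenol
Product: 28 methyl ether tert-butyl-{(2R)-3-[2-methoxy-4,6-bis(triisopropylsilyloxy)phenyl]-2-[2,2-dimethyl-5-(triisopropylsilyloxy)-2H-chromen-8-yl]propoxy}dimethylsilane
Conditions: MeI, K2CO3, acetone, 40 °C
Reagents that add atoms: iodomethane, CI
Why: Williamson O-methylation of the single free phenol, which fixes the C5 methoxy group; the aryl triisopropylsilyl ethers are meta to the phenoxide and too hindered to migrate or cleave under K2CO3 in acetone.

**Step 14**
Reactants: 28 methyl ether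
Product: 29 tetraol 4-[(2R)-3-hydroxy-2-(5-hydroxy-2,2-dimethyl-2H-chromen-8-yl)propyl]-5-methoxybenzene-1,3-diol
Conditions: Bu4NF (5 equiv), AcOH (5 equiv), THF, 0 °C to rt, argon
Reagents that add atoms: none
Why: Fluoride-mediated global desilylation (three aryl silyl ethers and one primary alkyl silyl ether), buffered with acetic acid so that the electron-rich polyphenol is not exposed to free phenoxide and air together.

**Step 15**
Reactants: 29 tetraol
Product: 30 target (3R)-3-(5-hydroxy-2,2-dimethyl-2H-chromen-8-yl)-5-methoxy-3,4-dihydro-2H-chromen-7-ol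
Conditions: PPh3, DIAD, THF (0.01 M), 0 °C to rt, argon
Reagents that add atoms: none
Why: Intramolecular Mitsunobu etherification: the primary alcohol is activated as its alkoxyphosphonium ion and displaced by the adjacent C8a phenol in a 6-exo-tet closure of ring C (O1–C2), the only ring size open to any of the three phenols, while C3 is not a reacting centre and keeps its R configuration.

**Compound list**
1 | 4-bromoresorcinol | Oc1ccc(Br)c(O)c1 | starting material
2 | 2-bromo-5-(triisopropylsilyloxy)phenol | Oc1cc(O[Si](C(C)C)(C(C)C)C(C)C)ccc1Br | intermediate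
3 | 3-chloro-3-methylbut-1-yne | C#CC(C)(C)Cl | starting material
4 | [4-bromo-3-(2-methylbut-3-yn-2-yloxy)phenoxy]triisopropylsilane | C#CC(C)(C)Oc1cc(O[Si](C(C)C)(C(C)C)C(C)C)ccc1Br | intermediate
5 | 6-bromo-2-(3-methylbuta-1,2-dien-1-yl)-3-(triisopropylsilyloxy)phenol (not isolated) | CC(C)=C=Cc1c(O)c(Br)ccc1O[Si](C(C)C)(C(C)C)C(C)C | intermediate
6 | 2-bromo-6-(3-methylbut-2-en-1-ylidene)-5-(triisopropylsilyloxy)cyclohexa-2,4-dien-1-one (not isolated) | CC(C)=CC=C1C(=O)C(Br)=CC=C1O[Si](C(C)C)(C(C)C)C(C)C | intermediate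
7 | 8-bromo-2,2-dimethyl-5-(triisopropylsilyloxy)-2H-chromene | Brc1ccc(O[Si](C(C)C)(C(C)C)C(C)C)c2c1OC(C)(C)C=C2 | intermediate
8 | [2,2-dimethyl-5-(triisopropylsilyloxy)-2H-chromen-8-yl]lithium (not isolated) | [Li]c1ccc(O[Si](C(C)C)(C(C)C)C(C)C)c2c1OC(C)(C)C=C2 | intermediate
9 | lithium [2,2-dimethyl-5-(triisopropylsilyloxy)-2H-chromen-8-yl]tri(propan-2-yloxy)borate (not isolated) | [Li+].CC(C)O[B-](OC(C)C)(OC(C)C)c1ccc(O[Si](C(C)C)(C(C)C)C(C)C)c2c1OC(C)(C)C=C2 | intermediate
10 | [2,2-dimethyl-5-(triisopropylsilyloxy)-2H-chromen-8-yl]boronic acid | OB(O)c1ccc(O[Si](C(C)C)(C(C)C)C(C)C)c2c1OC(C)(C)C=C2 | intermediate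
11 | furan-2(5H)-one | O=C1OCC=C1 | starting material
12 | (4R)-4-[2,2-dimethyl-5-(triisopropylsilyloxy)-2H-chromen-8-yl]oxolan-2-one | O=C1C[C@H](c2ccc(O[Si](C(C)C)(C(C)C)C(C)C)c3c2OC(C)(C)C=C3)CO1 | intermediate
13 | (4R)-4-[2,2-dimethyl-5-(triisopropylsilyloxy)-2H-chromen-8-yl]oxolan-2-ol (anomer mixture) | OC1C[C@H](c2ccc(O[Si](C(C)C)(C(C)C)C(C)C)c3c2OC(C)(C)C=C3)CO1 | intermediate
14 | (3R)-3-[2,2-dimethyl-5-(triisopropylsilyloxy)-2H-chromen-8-yl]-4-hydroxybutanal (not isolated) | O=CC[C@H](c1ccc(O[Si](C(C)C)(C(C)C)C(C)C)c2c1OC(C)(C)C=C2)CO | intermediate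
15 | (2R)-2-[2,2-dimethyl-5-(triisopropylsilyloxy)-2H-chromen-8-yl]pent-4-yn-1-ol | C#CC[C@H](c1ccc(O[Si](C(C)C)(C(C)C)C(C)C)c2c1OC(C)(C)C=C2)CO | intermediate
16 | tert-butyl-dimethyl-{[(2R)-2-[2,2-dimethyl-5-(triisopropylsilyloxy)-2H-chromen-8-yl]pent-4-yn-1-yl]oxy}silane | C#CC[C@H](c1ccc(O[Si](C(C)C)(C(C)C)C(C)C)c2c1OC(C)(C)C=C2)CO[Si](C)(C)C(C)(C)C | intermediate
17 | lithium acetylide of 16 (not isolated) | [Li]C#CC[C@H](c1ccc(O[Si](C(C)C)(C(C)C)C(C)C)c2c1OC(C)(C)C=C2)CO[Si](C)(C)C(C)(C)C | intermediate
18 | lithium (4R)-5-(tert-butyldimethylsilyloxy)-4-[2,2-dimethyl-5-(triisopropylsilyloxy)-2H-chromen-8-yl]pent-1-yn-1-olate (not isolated) | [Li]OC#CC[C@H](c1ccc(O[Si](C(C)C)(C(C)C)C(C)C)c2c1OC(C)(C)C=C2)CO[Si](C)(C)C(C)(C)C | intermediate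
19 | (4R)-5-(tert-butyldimethylsilyloxy)-4-[2,2-dimethyl-5-(triisopropylsilyloxy)-2H-chromen-8-yl]-1-(triisopropylsilyloxy)pent-1-yne | CC(C)[Si](C(C)C)(C(C)C)OC#CC[C@H](c1ccc(O[Si](C(C)C)(C(C)C)C(C)C)c2c1OC(C)(C)C=C2)CO[Si](C)(C)C(C)(C)C | intermediate
20 | 3-ethoxycyclobut-2-en-1-one | CCOC1=CC(=O)C1 | starting material
21 | cyclobutane-1,3-dione (enol form 3-hydroxycyclobut-2-en-1-one) | O=C1CC(=O)C1 | intermediate
22 | 3-(triisopropylsilyloxy)cyclobut-2-en-1-one | CC(C)[Si](C(C)C)(C(C)C)OC1=CC(=O)C1 | intermediate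
23 | 3-(triisopropylsilyloxy)buta-1,3-dien-1-one (not isolated) | C=C(O[Si](C(C)C)(C(C)C)C(C)C)C=C=O | intermediate
24 | 2-[(2R)-3-(tert-butyldimethylsilyloxy)-2-aryl-propyl]-3-(triisopropylsilyloxy)-4-[1-(triisopropylsilyloxy)ethenyl]cyclobut-2-en-1-one, aryl = 2,2-dimethyl-5-(triisopropylsilyloxy)-2H-chromen-8-yl (not isolated) | O=C1C(C[C@H](c2ccc(O[Si](C(C)C)(C(C)C)C(C)C)c3c2OC(C)(C)C=C3)CO[Si](C)(C)C(C)(C)C)=C(O[Si](C(C)C)(C(C)C)C(C)C)C1C(=C)O[Si](C(C)C)(C(C)C)C(C)C | intermediate
25 | 2-[(2R)-3-(tert-butyldimethylsilyloxy)-2-aryl-propyl]-3,5-bis(triisopropylsilyloxy)hexa-1,3,5-trien-1-one, same aryl (not isolated) | O=C=C(C[C@H](c1ccc(O[Si](C(C)C)(C(C)C)C(C)C)c2c1OC(C)(C)C=C2)CO[Si](C)(C)C(C)(C)C)C(O[Si](C(C)C)(C(C)C)C(C)C)=CC(=C)O[Si](C(C)C)(C(C)C)C(C)C | intermediate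
26 | 2-[(2R)-3-(tert-butyldimethylsilyloxy)-2-aryl-propyl]-3,5-bis(triisopropylsilyloxy)cyclohexa-2,4-dien-1-one, same aryl (not isolated) | O=C1CC(O[Si](C(C)C)(C(C)C)C(C)C)=CC(O[Si](C(C)C)(C(C)C)C(C)C)=C1C[C@H](c1ccc(O[Si](C(C)C)(C(C)C)C(C)C)c2c1OC(C)(C)C=C2)CO[Si](C)(C)C(C)(C)C | intermediate
27 | 2-[(2R)-3-(tert-butyldimethylsilyloxy)-2-[2,2-dimethyl-5-(triisopropylsilyloxy)-2H-chromen-8-yl]propyl]-3,5-bis(triisopropylsilyloxy)phenol | Oc1cc(O[Si](C(C)C)(C(C)C)C(C)C)cc(O[Si](C(C)C)(C(C)C)C(C)C)c1C[C@H](c1ccc(O[Si](C(C)C)(C(C)C)C(C)C)c2c1OC(C)(C)C=C2)CO[Si](C)(C)C(C)(C)C | intermediate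
28 | tert-butyl-{(2R)-3-[2-methoxy-4,6-bis(triisopropylsilyloxy)phenyl]-2-[2,2-dimethyl-5-(triisopropylsilyloxy)-2H-chromen-8-yl]propoxy}dimethylsilane | COc1cc(O[Si](C(C)C)(C(C)C)C(C)C)cc(O[Si](C(C)C)(C(C)C)C(C)C)c1C[C@H](c1ccc(O[Si](C(C)C)(C(C)C)C(C)C)c2c1OC(C)(C)C=C2)CO[Si](C)(C)C(C)(C)C | intermediate
29 | 4-[(2R)-3-hydroxy-2-(5-hydroxy-2,2-dimethyl-2H-chromen-8-yl)propyl]-5-methoxybenzene-1,3-diol | COc1cc(O)cc(O)c1C[C@H](c1ccc(O)c2c1OC(C)(C)C=C2)CO | intermediate
30 | (3R)-3-(5-hydroxy-2,2-dimethyl-2H-chromen-8-yl)-5-methoxy-3,4-dihydro-2H-chromen-7-ol (CNP0320659.1) | COc1cc(O)cc2c1C[C@H](c1ccc(O)c3c1OC(C)(C)C=C3)CO2 | target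

**Step count**
Total: 15 steps. Longest linear sequence: 13 steps (steps 1–9, then 12–15); the cyclobutenone branch (steps 10–11) joins at step 12.

**Steps most likely to fail**

1. Step 12 (benzannulation). The donor-stabilised silyloxycyclobutenone may open too slowly, so that thermal 1,3-silyl shift of the ynol ether to a silylketene, ketene dimerisation, or acylation of the product phenol by excess vinylketene overtakes the cascade. The fallback keeps the siloxyalkyne but moves the C7 oxygen to a later, separate operation. Setting out from 19, benzannulation in toluene at 80 °C with freshly prepared cyclobut-2-en-1-one F1 (from 3-bromocyclobutanone and n-Bu3N) should give the resorcinol monosilyl ether 2-alkyl-3-(triisopropylsilyloxy)phenol F2. Methylation (MeI, K2CO3, acetone) should give the anisole F3. Iridium-catalysed C–H borylation ([Ir(OMe)(cod)]2, 4,4′-di-tert-butyl-2,2′-bipyridine, B2pin2, THF, 80 °C) is expected at C7, the only arene C–H without an ortho substituent, giving the pinacol boronate F4. Oxidation (NaBO3·4H2O, THF/H2O, rt) should give the C7 phenol F5. Desilylation of F5 with Bu4NF/AcOH rejoins the route at tetraol 29.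

2. Step 5 (asymmetric conjugate arylation). Protodeboronation of the electron-rich ortho-alkoxy arylboronic acid may outrun carbometalation of the poorly reactive five-membered enoate, and the ortho substituent may erode facial discrimination. The fallback sets the stereocentre by hydride delivery instead of aryl delivery. Setting out from 10, Suzuki–Miyaura coupling with commercial 4-bromofuran-2(5H)-one (Pd(PPh3)4, K3PO4, dioxane/H2O, 60 °C) should give the β-aryl butenolide F6. Copper hydride asymmetric conjugate reduction (CuCl2·2H2O, NaOt-Bu, p-tol-BINAP of the enantiomer that delivers the 4R product, polymethylhydrosiloxane, t-AmOH, toluene, rt) then rejoins the route at lactone 12.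

3. Step 15 (Mitsunobu closure). The two phenols that cannot cyclise may be alkylated intermolecularly or captured by the phosphonium and azodicarboxylate reagents, and the electron-rich tetraol may oxidise in air during handling. The fallback closes ring C while the phenols are being unmasked. Setting out from 28, selective acid cleavage of the primary silyl ether (camphorsulfonic acid, MeOH/CH2Cl2, 0 °C) should give the primary alcohol F7, and MsCl/Et3N (CH2Cl2, 0 °C) the mesylate F8. Treatment of F8 with Bu4NF in THF cleaves the three aryl silyl ethers, and the liberated C8a phenoxide should displace the mesylate in a 6-exo-tet Williamson closure, arriving directly at target 30.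

**Further compounds**
F1 | step 12 | cyclobut-2-en-1-one | O=C1C=CC1
F2 | step 12 | 2-[(2R)-3-(tert-butyldimethylsilyloxy)-2-[2,2-dimethyl-5-(triisopropylsilyloxy)-2H-chromen-8-yl]propyl]-3-(triisopropylsilyloxy)phenol | Oc1cccc(O[Si](C(C)C)(C(C)C)C(C)C)c1C[C@H](c1ccc(O[Si](C(C)C)(C(C)C)C(C)C)c2c1OC(C)(C)C=C2)CO[Si](C)(C)C(C)(C)C
F3 | step 12 | tert-butyl-{(2R)-3-[2-methoxy-6-(triisopropylsilyloxy)phenyl]-2-[2,2-dimethyl-5-(triisopropylsilyloxy)-2H-chromen-8-yl]propoxy}dimethylsilane | COc1cccc(O[Si](C(C)C)(C(C)C)C(C)C)c1C[C@H](c1ccc(O[Si](C(C)C)(C(C)C)C(C)C)c2c1OC(C)(C)C=C2)CO[Si](C)(C)C(C)(C)C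
F4 | step 12 | 4-(4,4,5,5-tetramethyl-1,3,2-dioxaborolan-2-yl) derivative of F3 (boron para to the alkyl chain) | COc1cc(B2OC(C)(C)C(C)(C)O2)cc(O[Si](C(C)C)(C(C)C)C(C)C)c1C[C@H](c1ccc(O[Si](C(C)C)(C(C)C)C(C)C)c2c1OC(C)(C)C=C2)CO[Si](C)(C)C(C)(C)C
F5 | step 12 | 4-[(2R)-3-(tert-butyldimethylsilyloxy)-2-[2,2-dimethyl-5-(triisopropylsilyloxy)-2H-chromen-8-yl]propyl]-3-methoxy-5-(triisopropylsilyloxy)phenol | COc1cc(O)cc(O[Si](C(C)C)(C(C)C)C(C)C)c1C[C@H](c1ccc(O[Si](C(C)C)(C(C)C)C(C)C)c2c1OC(C)(C)C=C2)CO[Si](C)(C)C(C)(C)C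
F6 | step 5 | 4-[2,2-dimethyl-5-(triisopropylsilyloxy)-2H-chromen-8-yl]furan-2(5H)-one | O=C1C=C(c2ccc(O[Si](C(C)C)(C(C)C)C(C)C)c3c2OC(C)(C)C=C3)CO1
F7 | step 15 | (2R)-3-[2-methoxy-4,6-bis(triisopropylsilyloxy)phenyl]-2-[2,2-dimethyl-5-(triisopropylsilyloxy)-2H-chromen-8-yl]propan-1-ol | COc1cc(O[Si](C(C)C)(C(C)C)C(C)C)cc(O[Si](C(C)C)(C(C)C)C(C)C)c1C[C@H](c1ccc(O[Si](C(C)C)(C(C)C)C(C)C)c2c1OC(C)(C)C=C2)CO
F8 | step 15 | (2R)-3-[2-methoxy-4,6-bis(triisopropylsilyloxy)phenyl]-2-[2,2-dimethyl-5-(triisopropylsilyloxy)-2H-chromen-8-yl]propyl methanesulfonate | COc1cc(O[Si](C(C)C)(C(C)C)C(C)C)cc(O[Si](C(C)C)(C(C)C)C(C)C)c1C[C@H](c1ccc(O[Si](C(C)C)(C(C)C)C(C)C)c2c1OC(C)(C)C=C2)COS(C)(=O)=O
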